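**Retrosynthetic overview**

1. The target is reached by hydrogenolysis of a decabenzyl ether, which comes from a threefold Baeyer–Villiger oxidation and methanolysis of a pentaaryl tris-aldehyde; only C–O bonds are made, and all five benzene rings are bought.
2. Feature used (rings lettered A to E along the chain from the 2,4,6-trihydroxyphenyl end, C1 of each ring being the carbon bound to the oxygen of the preceding ring): in ring C the C4 hydroxyl between C3-OH and C5-OH, in ring D the C4 hydroxyl between C3-OH and C5–O–E, and in ring E the C4 hydroxyl between C3-OH and C5-OH each lie para to C1. A formyl group at C4 therefore activates fluoride displacement at C1, C3 and C5 and is afterwards exchanged for the hydroxyl.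
3. The tris-aldehyde is assembled by iterative SNAr in the order A, B, C, D, E: each phenoxide takes the fluorine para to the formyl group of the next fluorobenzaldehyde, then benzyl oxide takes the ortho fluorines. Ring B is built the same way and its formyl group is oxidised early to give the AB phenol.
4. Two oxygens cannot come from benzyl oxide at an ortho fluorine and are carried as MOM ethers: the O–D oxygen on C6 of ring C, which is meta to the formyl group (from 2,4,6-trifluorophenol by MOM protection and lithiation/formylation), and the O–E oxygen on C5 of ring D (from 2,4-difluoro-6-hydroxybenzaldehyde).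
5. Ring A comes from 2,4,6-trihydroxybenzaldehyde by benzylation and a Baeyer–Villiger oxidation.

Key step: step 17

Assumption: 2,4,6-trifluorophenol and 2,4-difluoro-6-hydroxybenzaldehyde (and, for the fallbacks only, 2-bromo-4,6-difluorophenol and 4-bromo-2,6-difluorobenzaldehyde) are taken as catalogue compounds.

In the names below, "AB-oxy" means the 2,6-bis(benzyloxy)-4-[2,4,6-tris(benzyloxy)phenoxy]phenoxy group.

**Route**

Step 1
Reactants: 1 2,4,6-trihydroxybenzaldehyde
Product: 2 2,4,6-tris(benzyloxy)benzaldehyde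
Conditions: BnBr (3.6 equiv), K2CO3, DMF, 60 °C
Reagents that add atoms: benzyl bromide, BrCc1ccccc1
Why: Williamson O-benzylation of all three phenols should proceed because the formyl group damps C-alkylation of the phloroglucinol ring, and excess bromide with heat drives the chelated ortho hydroxyls to react.

Step 2
Reactants: 2 2,4,6-tris(benzyloxy)benzaldehyde
Product: 4 2,4,6-tris(benzyloxy)phenol, via aryl formate 3 (not isolated)
Conditions: mCPBA, CH2Cl2, 0 °C → rt; aq. Na2S2O3; then K2CO3 (cat.), MeOH/THF, 0 °C, argon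
Reagents that add atoms: 3-chloroperoxybenzoic acid (mCPBA), OOC(=O)c1cccc(Cl)c1
Why: Baeyer–Villiger (Dakin-type) oxidation in which the trialkoxyphenyl group migrates in preference to hydride, followed by methanolysis of the formate under argon so that the electron-rich phenol is not oxidised further.

Step 3
Reactants: 4 2,4,6-tris(benzyloxy)phenol; 5 2,4,6-trifluorobenzaldehyde
Product: 6 2,6-difluoro-4-[2,4,6-tris(benzyloxy)phenoxy]benzaldehyde
Conditions: Cs2CO3, DMF, 0 °C → rt, argon
Reagents that add atoms: none
Why: Nucleophilic aromatic substitution (SNAr) at the fluorine para to the formyl group, which the bulky 2,6-disubstituted phenoxide should prefer over the ortho fluorines in a polar aprotic solvent where no cation bridges it to the carbonyl.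

Step 4
Reactants: 6 2,6-difluoro-4-[2,4,6-tris(benzyloxy)phenoxy]benzaldehyde; 7 benzyl alcohol
Product: 8 2,6-bis(benzyloxy)-4-[2,4,6-tris(benzyloxy)phenoxy]benzaldehyde
Conditions: BnOH (2.3 equiv), NaH, THF, 0 °C; then 6, THF/DMF, 0 °C → rt
Reagents that add atoms: benzyl alcohol (second equivalent), OCc1ccccc1
Why: Twofold SNAr of the formyl-activated ortho fluorines by two equivalents of preformed sodium benzyloxide, fluoride leaving far faster than the para aryloxide, with the low temperature keeping hydride transfer from the alkoxide to the aldehyde slow.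

Step 5
Reactants: 8 2,6-bis(benzyloxy)-4-[2,4,6-tris(benzyloxy)phenoxy]benzaldehyde
Product: 10 2,6-bis(benzyloxy)-4-[2,4,6-tris(benzyloxy)phenoxy]phenol (AB phenol), via aryl formate 9 (not isolated)
Conditions: mCPBA, CH2Cl2, 0 °C → rt; aq. Na2S2O3; then K2CO3 (cat.), MeOH/THF, 0 °C, argon
Reagents that add atoms: 3-chloroperoxybenzoic acid (mCPBA), OOC(=O)c1cccc(Cl)c1
Why: Baeyer–Villiger oxidation with aryl migration, favoured by the two ortho benzyloxy groups and the para aryloxy group, then formate methanolysis to the ring B phenol.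

Step 6
Reactants: 11 2,4,6-trifluorophenol
Product: 12 1,3,5-trifluoro-2-(methoxymethoxy)benzene
Conditions: MOMCl, K2CO3, acetone, 0 °C → rt
Reagents that add atoms: chloromethyl methyl ether (MOMCl), COCCl
Why: O-alkylation of the acidic phenol gives a MOM ether that is stable to the later bases and removable beside benzyl ethers.

Step 7
Reactants: 12 1,3,5-trifluoro-2-(methoxymethoxy)benzene
Product: 14 2,4,6-trifluoro-3-(methoxymethoxy)benzaldehyde, via aryllithium 13 (not isolated)
Conditions: LiN(i-Pr)2, THF, −78 °C; DMF, −78 °C; AcOH quench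
Reagents that add atoms: N,N-dimethylformamide, CN(C)C=O
Why: Directed ortho-lithiation at the C–H flanked by two fluorines (both such sites are equivalent) and formylation with DMF, held at −78 °C so that loss of LiF to an aryne does not set in.

Step 8
Reactants: 10 AB phenol; 14 2,4,6-trifluoro-3-(methoxymethoxy)benzaldehyde
Product: 15 4-(AB-oxy)-2,6-difluoro-3-(methoxymethoxy)benzaldehyde
Conditions: Cs2CO3, DMF, 0 °C → rt, argon
Reagents that add atoms: none
Why: SNAr at C4 of 14, para to the formyl group, which should be preferred because C2 is shielded on both sides by CHO and OMOM and C6 is deactivated by the para MOM-oxy donor.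

Step 9
Reactants: 15 4-(AB-oxy)-2,6-difluoro-3-(methoxymethoxy)benzaldehyde; 7 benzyl alcohol
Product: 16 2,6-bis(benzyloxy)-4-(AB-oxy)-3-(methoxymethoxy)benzaldehyde
Conditions: BnOH (2.5 equiv), NaH, THF, 0 °C; then 15, DMF, 0 → 40 °C
Reagents that add atoms: benzyl alcohol (second equivalent), OCc1ccccc1
Why: Twofold SNAr of the two ortho fluorines by two equivalents of sodium benzyloxide, with the MOM ether and the diaryl ethers inert to alkoxide.

Step 10
Reactants: 16 2,6-bis(benzyloxy)-4-(AB-oxy)-3-(methoxymethoxy)benzaldehyde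
Product: 17 2,6-bis(benzyloxy)-3-hydroxy-4-(AB-oxy)benzaldehyde (ABC phenol)
Conditions: conc. HCl (cat.), MeOH/THF, 40 °C; aqueous work-up
Reagents that add atoms: none
Why: Acid-catalysed acetal exchange removes the MOM group while benzyl and diaryl ethers stay intact, and any dimethyl acetal of the aldehyde reverts on aqueous work-up.

Step 11
Reactants: 18 2,4-difluoro-6-hydroxybenzaldehyde
Product: 19 2,4-difluoro-6-(methoxymethoxy)benzaldehyde
Conditions: MOMCl, K2CO3, acetone, 0 °C → rt
Reagents that add atoms: chloromethyl methyl ether (MOMCl), COCCl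
Why: O-alkylation with the very reactive chloromethyl ether is much faster at 0 °C than self-condensation of the poorly nucleophilic salicylaldehyde-type phenoxide.

Step 12
Reactants: 17 ABC phenol; 19 2,4-difluoro-6-(methoxymethoxy)benzaldehyde
Product: 20 ABCD fluoro aldehyde (17 etherified at its 3-oxygen with a 3-fluoro-4-formyl-5-(methoxymethoxy)phenyl group as ring D)
Conditions: Cs2CO3, DMF, rt → 50 °C, argon
Reagents that add atoms: none
Why: SNAr of the doubly flanked ring C phenoxide at the para fluorine of 19, which sits between two hydrogens, rather than at the ortho fluorine next to the formyl group.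

Step 13
Reactants: 20 ABCD fluoro aldehyde; 7 benzyl alcohol
Product: 21 ABCD aldehyde with ring D = 3-(benzyloxy)-4-formyl-5-(methoxymethoxy)phenyl
Conditions: BnOH (1.3 equiv), NaH, THF, 0 °C; then 20, DMF, 0 °C → rt
Reagents that add atoms: none
Why: SNAr of the single remaining formyl-activated fluorine by sodium benzyloxide, the only carbon–fluorine bond left in the molecule.

Step 14
Reactants: 21 ABCD aldehyde with MOM ether on ring D
Product: 22 ABCD phenol with ring D = 3-(benzyloxy)-4-formyl-5-hydroxyphenyl
Conditions: conc. HCl (cat.), MeOH/THF, 40 °C; aqueous work-up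
Reagents that add atoms: none
Why: Acid-catalysed cleavage of the MOM ether ortho to the formyl group, eased by the hydrogen bond in the salicylaldehyde product and leaving the benzyl ethers untouched.

Step 15
Reactants: 22 ABCD phenol; 5 2,4,6-trifluorobenzaldehyde
Product: 23 pentaaryl difluoro tris-aldehyde (22 etherified at the ring D hydroxyl with a 3,5-difluoro-4-formylphenyl group as ring E)
Conditions: 5 (2 equiv), Cs2CO3, DMF, 0 °C → rt, argon
Reagents that add atoms: none
Why: SNAr at the para fluorine of the strongly activated trifluorobenzaldehyde, used in excess, with the caesium phenoxide in DMF so that cation bridging to the ortho positions is minimised.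

Step 16
Reactants: 23 pentaaryl difluoro tris-aldehyde; 7 benzyl alcohol
Product: 24 decabenzyl tris-aldehyde (formyl at C4 of rings C, D and E; benzyloxy at both ortho positions of ring E)
Conditions: BnOH (2.5 equiv), NaH, THF, 0 °C; then 23, DMF, 0 °C → rt
Reagents that add atoms: benzyl alcohol (second equivalent), OCc1ccccc1
Why: Twofold SNAr of the ring E ortho fluorines by two equivalents of sodium benzyloxide, the fluorinated ring being the most electrophilic of the three formyl-bearing rings.

Step 17
Reactants: 24 decabenzyl tris-aldehyde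
Product: 26 decabenzyl triol (free hydroxyl at C4 of rings C, D and E), via tris-formate 25 (not isolated)
Conditions: mCPBA (4 equiv), CH2Cl2, 0 °C → rt; aq. Na2S2O3; then K2CO3 (cat.), MeOH/THF, 0 °C, argon
Reagents that add atoms: 3-chloroperoxybenzoic acid (mCPBA), OOC(=O)c1cccc(Cl)c1
Why: Each formyl carbonyl takes up the peracid to give a tetrahedral peroxy adduct, and the aryl group shifts from carbon to oxygen with loss of 3-chlorobenzoate, so that three aryl formates form; catalytic carbonate in methanol then transesterifies them to the three phenols. The closest known reaction type is the Baeyer–Villiger (Dakin-type) oxidation of electron-rich benzaldehydes to aryl formates. No ring is closed and no stereocentre is created; the three new bonds are the C4–O bonds of rings C, D and E. The step needs aryl migration to win over hydride migration at all three aldehydes, which the two ortho oxygens and the para aryloxy group on each formyl-bearing ring secure by raising the migratory aptitude of the aryl group. It also needs the aldehydes to react before the electron-rich rings do, which low temperature and a small excess of peracid favour, and the new phenols stay masked as formates until the oxidant has been destroyed.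

Step 18
Reactants: 26 decabenzyl triol
Product: 27 target pentaaryl tetraether polyphenol (CNP0154768.0)
Conditions: H2 (1 atm), Pd/C, THF/MeOH, rt; handled under argon
Reagents that add atoms: none
Why: Heterogeneous hydrogenolysis cleaves the ten benzyl aryl ethers while diaryl ethers and free phenols are untouched.

**Compound list**

1 | 2,4,6-trihydroxybenzaldehyde | O=Cc1c(O)cc(O)cc1O | starting material
2 | 2,4,6-tris(benzyloxy)benzaldehyde | O=Cc1c(OCc2ccccc2)cc(OCc2ccccc2)cc1OCc1ccccc1 | intermediate
3 | 2,4,6-tris(benzyloxy)phenyl formate | O=COc1c(OCc2ccccc2)cc(OCc2ccccc2)cc1OCc1ccccc1 | intermediate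
4 | 2,4,6-tris(benzyloxy)phenol | Oc1c(OCc2ccccc2)cc(OCc2ccccc2)cc1OCc1ccccc1 | intermediate
5 | 2,4,6-trifluorobenzaldehyde | O=Cc1c(F)cc(F)cc1F | starting material
6 | 2,6-difluoro-4-[2,4,6-tris(benzyloxy)phenoxy]benzaldehyde | O=Cc1c(F)cc(Oc2c(OCc3ccccc3)cc(OCc3ccccc3)cc2OCc2ccccc2)cc1F | intermediate
7 | benzyl alcohol | OCc1ccccc1 | starting material
8 | 2,6-bis(benzyloxy)-4-[2,4,6-tris(benzyloxy)phenoxy]benzaldehyde | O=Cc1c(OCc2ccccc2)cc(Oc2c(OCc3ccccc3)cc(OCc3ccccc3)cc2OCc2ccccc2)cc1OCc1ccccc1 | intermediate
9 | 2,6-bis(benzyloxy)-4-[2,4,6-tris(benzyloxy)phenoxy]phenyl formate | O=COc1c(OCc2ccccc2)cc(Oc2c(OCc3ccccc3)cc(OCc3ccccc3)cc2OCc2ccccc2)cc1OCc1ccccc1 | intermediate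
10 | 2,6-bis(benzyloxy)-4-[2,4,6-tris(benzyloxy)phenoxy]phenol (AB phenol) | Oc1c(OCc2ccccc2)cc(Oc2c(OCc3ccccc3)cc(OCc3ccccc3)cc2OCc2ccccc2)cc1OCc1ccccc1 | intermediate
11 | 2,4,6-trifluorophenol | Oc1c(F)cc(F)cc1F | starting material
12 | 1,3,5-trifluoro-2-(methoxymethoxy)benzene | COCOc1c(F)cc(F)cc1F | intermediate
13 | 2,4,6-trifluoro-3-(methoxymethoxy)phenyllithium | COCOc1c(F)cc(F)c([Li])c1F | intermediate
14 | 2,4,6-trifluoro-3-(methoxymethoxy)benzaldehyde | COCOc1c(F)cc(F)c(C=O)c1F | intermediate
15 | 4-(AB-oxy)-2,6-difluoro-3-(methoxymethoxy)benzaldehyde | COCOc1c(Oc2c(OCc3ccccc3)cc(Oc3c(OCc4ccccc4)cc(OCc4ccccc4)cc3OCc3ccccc3)cc2OCc2ccccc2)cc(F)c(C=O)c1F | intermediate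
16 | 2,6-bis(benzyloxy)-4-(AB-oxy)-3-(methoxymethoxy)benzaldehyde | COCOc1c(Oc2c(OCc3ccccc3)cc(Oc3c(OCc4ccccc4)cc(OCc4ccccc4)cc3OCc3ccccc3)cc2OCc2ccccc2)cc(OCc2ccccc2)c(C=O)c1OCc1ccccc1 | intermediate
17 | 2,6-bis(benzyloxy)-3-hydroxy-4-(AB-oxy)benzaldehyde (ABC phenol) | Oc1c(Oc2c(OCc3ccccc3)cc(Oc3c(OCc4ccccc4)cc(OCc4ccccc4)cc3OCc3ccccc3)cc2OCc2ccccc2)cc(OCc2ccccc2)c(C=O)c1OCc1ccccc1 | intermediate
18 | 2,4-difluoro-6-hydroxybenzaldehyde | O=Cc1c(O)cc(F)cc1F | starting material
19 | 2,4-difluoro-6-(methoxymethoxy)benzaldehyde | COCOc1cc(F)cc(F)c1C=O | intermediate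
20 | ABCD fluoro aldehyde: 17 etherified at O-3 with 3-fluoro-4-formyl-5-(methoxymethoxy)phenyl (ring D) | COCOc1cc(Oc2c(Oc3c(OCc4ccccc4)cc(Oc4c(OCc5ccccc5)cc(OCc5ccccc5)cc4OCc4ccccc4)cc3OCc3ccccc3)cc(OCc3ccccc3)c(C=O)c2OCc2ccccc2)cc(F)c1C=O | intermediate
21 | ABCD aldehyde: ring D = 3-(benzyloxy)-4-formyl-5-(methoxymethoxy)phenyl | COCOc1cc(Oc2c(Oc3c(OCc4ccccc4)cc(Oc4c(OCc5ccccc5)cc(OCc5ccccc5)cc4OCc4ccccc4)cc3OCc3ccccc3)cc(OCc3ccccc3)c(C=O)c2OCc2ccccc2)cc(OCc2ccccc2)c1C=O | intermediate
22 | ABCD phenol: ring D = 3-(benzyloxy)-4-formyl-5-hydroxyphenyl | Oc1cc(Oc2c(Oc3c(OCc4ccccc4)cc(Oc4c(OCc5ccccc5)cc(OCc5ccccc5)cc4OCc4ccccc4)cc3OCc3ccccc3)cc(OCc3ccccc3)c(C=O)c2OCc2ccccc2)cc(OCc2ccccc2)c1C=O | intermediate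
23 | pentaaryl difluoro tris-aldehyde: ring E = 3,5-difluoro-4-formylphenyl on the ring D oxygen of 22 | O=Cc1c(F)cc(Oc2cc(Oc3c(Oc4c(OCc5ccccc5)cc(Oc5c(OCc6ccccc6)cc(OCc6ccccc6)cc5OCc5ccccc5)cc4OCc4ccccc4)cc(OCc4ccccc4)c(C=O)c3OCc3ccccc3)cc(OCc3ccccc3)c2C=O)cc1F | intermediate
24 | decabenzyl pentaaryl tetraether tris-aldehyde (formyl at C4 of rings C, D and E) | O=Cc1c(OCc2ccccc2)cc(Oc2cc(Oc3c(Oc4c(OCc5ccccc5)cc(Oc5c(OCc6ccccc6)cc(OCc6ccccc6)cc5OCc5ccccc5)cc4OCc4ccccc4)cc(OCc4ccccc4)c(C=O)c3OCc3ccccc3)cc(OCc3ccccc3)c2C=O)cc1OCc1ccccc1 | intermediate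
25 | decabenzyl tris-formate (formyloxy at C4 of rings C, D and E) | O=COc1c(OCc2ccccc2)cc(Oc2cc(Oc3c(Oc4c(OCc5ccccc5)cc(Oc5c(OCc6ccccc6)cc(OCc6ccccc6)cc5OCc5ccccc5)cc4OCc4ccccc4)cc(OCc4ccccc4)c(OC=O)c3OCc3ccccc3)cc(OCc3ccccc3)c2OC=O)cc1OCc1ccccc1 | intermediate
26 | decabenzyl triol (hydroxyl at C4 of rings C, D and E) | Oc1c(OCc2ccccc2)cc(Oc2cc(Oc3c(Oc4c(OCc5ccccc5)cc(Oc5c(OCc6ccccc6)cc(OCc6ccccc6)cc5OCc5ccccc5)cc4OCc4ccccc4)cc(OCc4ccccc4)c(O)c3OCc3ccccc3)cc(OCc3ccccc3)c2O)cc1OCc1ccccc1 | intermediate
27 | CNP0154768.0, pentaaryl tetraether polyphenol | Oc1cc(O)c(Oc2cc(O)c(Oc3cc(O)c(O)c(O)c3Oc3cc(O)c(O)c(Oc4cc(O)c(O)c(O)c4)c3)c(O)c2)c(O)c1 | target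

**Step count**

Total: 18 steps. Longest linear sequence: 15 steps (steps 1–5, 8–10, 12–18); steps 6–7 and step 11 are side branches.

**Three steps most likely to fail**

1. Step 17 (threefold Baeyer–Villiger oxidation). At the most crowded formyl group, on ring C between two benzyloxy groups, hydride rather than aryl may shift in the peroxy adduct and give a benzoic acid. A formate may also be cleaved while peracid is still present, so that a freed electron-rich phenol is oxidised on towards a quinone. With three sites, partial conversion would give mixtures. The fallback sets out from 24 and turns each formyl group into an acetyl group, so that the aryl group competes with methyl instead of hydride and the phenols emerge as sturdier acetates. MeMgBr (THF, 0 °C) should add to the three aldehydes to give the tris(1-hydroxyethyl) compound F1, a mixture of diastereomers whose stereocentres are removed in the next operation. Dess–Martin periodinane (NaHCO3, CH2Cl2) should give the tris(acetyl) compound F2. Baeyer–Villiger oxidation with mCPBA (CH2Cl2, cat. TFA) should give the tris(acetate) F3, and K2CO3 in MeOH/THF should cleave the acetates, which brings the route back at 26.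

2. Step 8 (first ether bond to the ring C unit). The phenoxide may attack the ortho fluorine at C6 of 14, which is flanked only by hydrogen, in competition with the para fluorine, and the coupling may be slow because both partners carry ortho substituents. Either would give regioisomeric mixtures. The fallback fixes the site by a bromine and forms the ether by copper catalysis. It sets out from 10, and the new ring C partner is made from 2-bromo-4,6-difluorophenol. MOMCl/K2CO3 should give 1-bromo-3,5-difluoro-2-(methoxymethoxy)benzene F4. LiN(i-Pr)2 at −78 °C should remove the proton between the two fluorines to give 4-bromo-2,6-difluoro-3-(methoxymethoxy)phenyllithium F5, which DMF followed by an acetic acid quench should convert into 4-bromo-2,6-difluoro-3-(methoxymethoxy)benzaldehyde F6. Sodium benzyloxide (BnOH, NaH, DMF) should displace only the two formyl-activated fluorines, bromide being a far poorer leaving group in SNAr, to give 2,6-bis(benzyloxy)-4-bromo-3-(methoxymethoxy)benzaldehyde F7. Ullmann ether coupling of 10 with F7 (CuI, picolinic acid, K3PO4, DMSO, 90 °C, argon) should then give 16, where the route is rejoined.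

3. Step 15 (attachment of ring E). The ring D phenoxide is a chelating salicylaldehyde-type nucleophile of low reactivity and modest bulk, so attack at an ortho fluorine of 5 through cation bridging to the formyl oxygen, or a second arylation, may compete with para attack. The benzyl oxide treatment that follows, on a molecule with three aldehydes, adds exposure to hydride transfer. The fallback sets out from 22 and brings ring E in with its benzyloxy groups already in place and its coupling site marked by bromine. 4-Bromo-2,6-difluorobenzaldehyde with BnOH/NaH in DMF should give 2,6-bis(benzyloxy)-4-bromobenzaldehyde F8. Ullmann ether coupling of 22 with F8 (CuI, picolinic acid, K3PO4, DMSO, 90 °C, argon) should give 24 directly, bypassing steps 15 and 16; the route is rejoined at 24.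

**Further compounds**

F1 | step 17 | decabenzyl tris(1-hydroxyethyl) compound (1-hydroxyethyl at C4 of rings C, D and E; mixture of diastereomers) | CC(O)c1c(OCc2ccccc2)cc(Oc2cc(Oc3c(Oc4c(OCc5ccccc5)cc(Oc5c(OCc6ccccc6)cc(OCc6ccccc6)cc5OCc5ccccc5)cc4OCc4ccccc4)cc(OCc4ccccc4)c(C(C)O)c3OCc3ccccc3)cc(OCc3ccccc3)c2C(C)O)cc1OCc1ccccc1
F2 | step 17 | decabenzyl tris(acetyl) compound (acetyl at C4 of rings C, D and E) | CC(=O)c1c(OCc2ccccc2)cc(Oc2cc(Oc3c(Oc4c(OCc5ccccc5)cc(Oc5c(OCc6ccccc6)cc(OCc6ccccc6)cc5OCc5ccccc5)cc4OCc4ccccc4)cc(OCc4ccccc4)c(C(C)=O)c3OCc3ccccc3)cc(OCc3ccccc3)c2C(C)=O)cc1OCc1ccccc1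
F3 | step 17 | decabenzyl tris(acetate) (acetoxy at C4 of rings C, D and E) | CC(=O)Oc1c(OCc2ccccc2)cc(Oc2cc(Oc3c(Oc4c(OCc5ccccc5)cc(Oc5c(OCc6ccccc6)cc(OCc6ccccc6)cc5OCc5ccccc5)cc4OCc4ccccc4)cc(OCc4ccccc4)c(OC(C)=O)c3OCc3ccccc3)cc(OCc3ccccc3)c2OC(C)=O)cc1OCc1ccccc1
F4 | step 8 | 1-bromo-3,5-difluoro-2-(methoxymethoxy)benzene | COCOc1c(Br)cc(F)cc1F
F5 | step 8 | 4-bromo-2,6-difluoro-3-(methoxymethoxy)phenyllithium | COCOc1c(Br)cc(F)c([Li])c1F
F6 | step 8 | 4-bromo-2,6-difluoro-3-(methoxymethoxy)benzaldehyde | COCOc1c(Br)cc(F)c(C=O)c1F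
F7 | step 8 | 2,6-bis(benzyloxy)-4-bromo-3-(methoxymethoxy)benzaldehyde | COCOc1c(Br)cc(OCc2ccccc2)c(C=O)c1OCc1ccccc1
F8 | step 15 | 2,6-bis(benzyloxy)-4-bromobenzaldehyde | O=Cc1c(OCc2ccccc2)cc(Br)cc1OCc1ccccc1
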